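The route rests on opening ring C of the lower flavan-3,4-diol unit at O1–C8a and C2–C3. O1 and C4 are ortho on ring A (C8a, C4a), and C2, C3 and C4 carry all-cis substituents, the pattern of a syn-reduced flat chromenone. So an ortho-fluoroaryl α-alkoxymethyl ketone is C-acylated at C3 by 4-benzyloxybenzoyl chloride and the diketonate oxygen displaces fluoride at C8a in the same pot, giving a 3-alkoxyflavone. Asymmetric hydrogenation then sets C2 and C3, and hydride sets C4. The cis-ketone, epimerized at C3, also supplies both upper units, which are joined by a boron-directed cis and a silver-promoted trans C4 arylation.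

Key step: step 4

Remark: flavan numbering is used (O1, C2, C3, C4, C4a, C5–C8, C8a; ring B is the 2-aryl ring). The "lower unit" is the flavan-3,4-diol unit, the "middle unit" is the one whose C4 is bound to C6 of the lower unit, and the "top unit" is the terminal one whose C4 is bound to C6 of the middle unit.
Assumption: the (R,R)-ligand in step 5 is taken to deliver hydrogen to the face that gives the 2R series; if the sense is opposite, the (S,S)-ligand is used.

Step 1
Reactants: 1 4-methoxybenzyl alcohol; 2 2-chloro-N-methoxy-N-methylacetamide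
Product: 3 N-methoxy-2-[(4-methoxybenzyl)oxy]-N-methylacetamide
Conditions: NaH, THF, 0 °C to rt
Reagents that add atoms: none
Why: Williamson ether synthesis, in which the sodium alkoxide of 1 displaces the activated α-chloride of 2 by SN2 while the Weinreb amide is not attacked by an alkoxide at this temperature.

Step 2
Reactants: 4 3-fluorocatechol
Product: 5 1,2-bis(benzyloxy)-3-fluorobenzene
Conditions: BnBr (2.2 equiv), K2CO3, DMF, 60 °C
Reagents that add atoms: benzyl bromide, BrCc1ccccc1
Why: Double Williamson O-benzylation of the two phenols.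

Step 3
Reactants: 5 1,2-bis(benzyloxy)-3-fluorobenzene; 3 N-methoxy-2-[(4-methoxybenzyl)oxy]-N-methylacetamide
Product: 7 1-[3,4-bis(benzyloxy)-2-fluorophenyl]-2-[(4-methoxybenzyl)oxy]ethan-1-one, via aryllithium 6 (not isolated)
Conditions: n-BuLi (1.05 equiv), THF, −78 °C; then 3, −78 to 0 °C; aq NH4Cl
Reagents that add atoms: none
Why: Directed ortho-lithiation next to fluorine (the most acidic ring C–H, the site known for 3-fluoroveratrole) followed by Weinreb ketone synthesis, the chelated tetrahedral adduct preventing over-addition.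

Step 4
Reactants: 7 1-[3,4-bis(benzyloxy)-2-fluorophenyl]-2-[(4-methoxybenzyl)oxy]ethan-1-one; 8 4-(benzyloxy)benzoyl chloride
Product: 10 7,8-bis(benzyloxy)-2-[4-(benzyloxy)phenyl]-3-[(4-methoxybenzyl)oxy]-4H-chromen-4-one, via lithium diketonate 9 (not isolated)
Conditions: LiN(SiMe3)2 (2.2 equiv), THF, −78 °C; 8, −78 to 0 °C; then DMF added, THF distilled off, 90 °C
Reagents that add atoms: none
Why: The lithium enolate of 7 is C-acylated at C3 by 8 (Claisen-type acylation, forming C2–C3), and the second equivalent of base converts the 2-alkoxy-1,3-diketone at once into lithium diketonate 9. On heating in DMF the enolate oxygen on the aroyl carbon (the future O1) adds to C8a, which carries fluorine ortho to the C4 carbonyl, and the Meisenheimer adduct expels lithium fluoride (SNAr, forming O1–C8a), so that ring C closes by a 6-exo-trig addition–elimination on ring A. The closest known reaction type is the one-pot synthesis of flavones from 2′-fluoroacetophenones and aroyl chlorides by acylation and intramolecular O-arylation, the halide variant of the Baker–Venkataraman logic. No stereocentre is created: C2 and C3 are deliberately left sp2 so that the following reductions can add hydrogen to C2, C3 and C4 from one face, which is the all-cis pattern of the lower unit. The step needs C- over O-acylation (lithium enolate chelated by the α-alkoxy group in THF at low temperature, any enol ester being recycled by transacylation) and O- over C-arylation (attack through C3 would need a four-membered ring), and fluorine is the only leaving group and sits ortho to the activating carbonyl.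

Step 5
Reactants: 10 7,8-bis(benzyloxy)-2-[4-(benzyloxy)phenyl]-3-[(4-methoxybenzyl)oxy]-4H-chromen-4-one
Product: 11 (2R,3S)-7,8-bis(benzyloxy)-2-[4-(benzyloxy)phenyl]-3-[(4-methoxybenzyl)oxy]chroman-4-one (2,3-cis)
Conditions: catalyst preformed from [Ru(cod)(2-methylallyl)2] (5 mol%), 1,3-bis[(1R)-1-(naphthalen-1-yl)ethyl]-4,5-dihydroimidazolium tetrafluoroborate (10 mol%), KOtBu (10 mol%) in n-hexane at 70 °C; H2 (50 bar), toluene/n-hexane, 0 °C, stopped when 10 is consumed; filtration through neutral silica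
Reagents that add atoms: none
Why: Asymmetric hydrogenation of the C2=C3 bond of a flavone with a chiral ruthenium N-heterocyclic carbene catalyst, a known reaction of flavones and chromones, should add H2 syn from the catalyst-selected face and so set C2 (R) and C3 (S) together as the 2,3-cis ketone, the aryl-conjugated carbonyl being reduced more slowly so that the run can be stopped at this stage.

Step 6
Reactants: 11 (2R,3S)-7,8-bis(benzyloxy)-2-[4-(benzyloxy)phenyl]-3-[(4-methoxybenzyl)oxy]chroman-4-one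
Product: 12 (2R,3R,4R)-7,8-bis(benzyloxy)-2-[4-(benzyloxy)phenyl]-3-[(4-methoxybenzyl)oxy]chroman-4-ol (2,3-cis-3,4-cis)
Conditions: NaBH4, CeCl3·7H2O, MeOH/THF, −40 °C
Reagents that add atoms: none
Why: Luche reduction of the C4 carbonyl under near-neutral conditions that do not epimerize C3, in which hydride enters anti to the axial 3-alkoxy group so that the 4-OH ends up cis to the 3-alkoxy and 2-aryl groups (substrate control, the known course for 2,3-cis-dihydroflavonols).

Step 7
Reactants: 12 (2R,3R,4R)-7,8-bis(benzyloxy)-2-[4-(benzyloxy)phenyl]-3-[(4-methoxybenzyl)oxy]chroman-4-ol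
Product: 13 (2R,3S,4R)-7,8-bis(benzyloxy)-2-[4-(benzyloxy)phenyl]-3-[(4-methoxybenzyl)oxy]chroman-4-yl acetate (all-cis; same spatial arrangement as 12)
Conditions: Ac2O, pyridine, DMAP (cat.), CH2Cl2, rt
Reagents that add atoms: acetic anhydride, CC(=O)OC(C)=O
Why: DMAP-catalysed esterification masks the benzylic 4-OH so that it cannot act as an O-nucleophile in the later coupling.

Step 8
Reactants: 11 (2R,3S)-7,8-bis(benzyloxy)-2-[4-(benzyloxy)phenyl]-3-[(4-methoxybenzyl)oxy]chroman-4-one
Product: 14 (2R,3R)-7,8-bis(benzyloxy)-2-[4-(benzyloxy)phenyl]-3-[(4-methoxybenzyl)oxy]chroman-4-one (2,3-trans)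
Conditions: Et3N (2 equiv), CH2Cl2/MeOH, rt
Reagents that add atoms: none
Why: Base-mediated epimerization at C3 through the enol, which under thermodynamic control places the 3-alkoxy group equatorial and trans to the 2-aryl group, while C2 is untouched because the mild amine does not open the pyranone ring.

Step 9
Reactants: 14 (2R,3R)-7,8-bis(benzyloxy)-2-[4-(benzyloxy)phenyl]-3-[(4-methoxybenzyl)oxy]chroman-4-one
Product: 15 (2R,3R)-7,8-bis(benzyloxy)-2-[4-(benzyloxy)phenyl]-3-hydroxychroman-4-one (2,3-trans)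
Conditions: DDQ (1.3 equiv), CH2Cl2/pH 7 buffer, rt
Reagents that add atoms: none
Why: Oxidative cleavage of the 4-methoxybenzyl ether (hydride abstraction by DDQ, then hydrolysis of the oxocarbenium ion), which the phenolic benzyl ethers and the deactivated flavanone core should survive.

Step 10
Reactants: 15 (2R,3R)-7,8-bis(benzyloxy)-2-[4-(benzyloxy)phenyl]-3-hydroxychroman-4-one
Product: 16 (2R,3S,4R)-7,8-bis(benzyloxy)-2-[4-(benzyloxy)phenyl]chromane-3,4-diol (2,3-trans-3,4-trans)
Conditions: NaBH4, MeOH/THF, 0 °C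
Reagents that add atoms: none
Why: Hydride reduction of a 2,3-trans-dihydroflavonol with axial attack at C4 gives the equatorial 4-OH (3,4-trans), the established outcome for this class; the C4 configuration is in any case lost when C4 is ionized later.

Step 11
Reactants: 16 (2R,3S,4R)-7,8-bis(benzyloxy)-2-[4-(benzyloxy)phenyl]chromane-3,4-diol
Product: 17 (2R,3S,4R)-7,8-bis(benzyloxy)-2-[4-(benzyloxy)phenyl]-6-bromochromane-3,4-diol
Conditions: NBS (1.0 equiv), CH2Cl2, −20 °C
Reagents that add atoms: N-bromosuccinimide, O=C1CCC(=O)N1Br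
Why: Electrophilic aromatic bromination at C6, the only ring A position that is ortho to the 7-benzyloxy group and para to O1; the bromine blocks C6 of the future top unit and is the handle for boron in the middle unit.

Step 12
Reactants: 17 (2R,3S,4R)-7,8-bis(benzyloxy)-2-[4-(benzyloxy)phenyl]-6-bromochromane-3,4-diol
Product: 18 (2R,3R,4R)-7,8-bis(benzyloxy)-2-[4-(benzyloxy)phenyl]-6-bromochromane-3,4-diyl diacetate (2,3-trans-3,4-trans)
Conditions: Ac2O, pyridine, DMAP (cat.), CH2Cl2, rt
Reagents that add atoms: acetic anhydride, CC(=O)OC(C)=O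
Why: Esterification installs the C4 leaving group and the participating 3-acetate.

Step 13
Reactants: 18 (2R,3R,4R)-7,8-bis(benzyloxy)-2-[4-(benzyloxy)phenyl]-6-bromochromane-3,4-diyl diacetate
Product: 19 (2R,3R,4R)-4-(benzylsulfanyl)-7,8-bis(benzyloxy)-2-[4-(benzyloxy)phenyl]-6-bromochroman-3-yl acetate (2,3-trans-3,4-trans)
Conditions: BnSH (1.5 equiv), TMSOTf (0.1 equiv), CH2Cl2, −78 to −40 °C
Reagents that add atoms: phenylmethanethiol, SCc1ccccc1
Why: Lewis-acid-catalysed SN1 thiolysis, in which the C4 acetate ionizes with participation of the 3-acetate (dioxolenium ion) and the thiol opens it anti to give the 3,4-trans thioether.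

Step 14
Reactants: 19 (2R,3R,4R)-4-(benzylsulfanyl)-7,8-bis(benzyloxy)-2-[4-(benzyloxy)phenyl]-6-bromochroman-3-yl acetate
Product: 20 [(2R,3R,4R)-3-acetoxy-4-(benzylsulfanyl)-7,8-bis(benzyloxy)-2-[4-(benzyloxy)phenyl]chroman-6-yl]boronic acid
Conditions: B2(OH)4 (3 equiv), (XPhos)Pd(2′-amino-1,1′-biphenyl-2-yl)Cl (second-generation XPhos palladacycle, 2 mol%), XPhos (4 mol%), KOAc (3 equiv), EtOH, 70 °C
Reagents that add atoms: tetrahydroxydiboron, OB(O)B(O)O
Why: Miyaura borylation of the aryl bromide with tetrahydroxydiboron gives the boronic acid directly, and the secondary acetate and the thioether are inert to the weak acetate base.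

Step 15
Reactants: 20 [(2R,3R,4R)-3-acetoxy-4-(benzylsulfanyl)-7,8-bis(benzyloxy)-2-[4-(benzyloxy)phenyl]chroman-6-yl]boronic acid; 17 (2R,3S,4R)-7,8-bis(benzyloxy)-2-[4-(benzyloxy)phenyl]-6-bromochromane-3,4-diol
Product: 22 protected dimer in which C4 of the 6-bromo top unit (2,3-trans-3,4-cis; free 3-OH) is bound to C6 of the middle unit (3-O-acetyl; 4-benzylsulfanyl; 2,3-trans-3,4-trans), via boronic ester 21 (not isolated)
Conditions: 4 Å molecular sieves, CH2Cl2, rt; then (CF3)2CHOH added (CH2Cl2/(CF3)2CHOH 4:1), 0 °C to rt; aqueous NaHCO3/sorbitol work-up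
Reagents that add atoms: none
Why: Proposed new method: the 3-OH of diol 17 condenses with boronic acid 20 to boronic ester 21, whose boron also engages the neighbouring benzylic 4-OH; hexafluoroisopropanol then assists heterolysis of the C4–O bond to the cation stabilized by the para 7-benzyloxy group and O1, and the aryl group migrates from the O3-bound borate to C4 through a five-membered transition state, so that C6 of the middle unit is delivered ipso and on the face of O3 (3,4-cis, opposite to the intermolecular preference), C6 of 17 being blocked by bromine and the thioether of 20 staying inert without a thiophile; the closest known reaction types are the Petasis borono-Mannich reaction of α-hydroxy aldehydes, the cis-selective addition of boronates to N-acyliminium ions bearing a vicinal hydroxyl group, and boronic acid or fluoroalcohol-promoted Friedel–Crafts alkylation with benzylic alcohols.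

Step 16
Reactants: 22 protected dimer (top unit bound through C4 to C6 of the 4-benzylsulfanyl middle unit); 13 (2R,3S,4R)-7,8-bis(benzyloxy)-2-[4-(benzyloxy)phenyl]-3-[(4-methoxybenzyl)oxy]chroman-4-yl acetate
Product: 23 protected trimer (top unit: 6-bromo plus free 3-OH; middle unit: 3-O-acetyl; lower unit: 3-O-(4-methoxybenzyl) plus 4-O-acetyl; nine phenolic benzyl ethers; C4 of the middle unit bound to C6 of the lower unit in 3,4-trans configuration)
Conditions: AgOSO2CF3 (2 equiv), 2,6-di-tert-butyl-4-methylpyridine (2.5 equiv), 4 Å molecular sieves, CH2Cl2, −40 to 0 °C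
Reagents that add atoms: none
Why: Silver-promoted (thiophilic) ionization of the 4-benzylthio group and Friedel–Crafts alkylation of 13 at C6 (ortho to 7-OBn, para to O1), in which the 3-acetate of the middle unit bridges the C4 cation on the face of O3 so that the arene enters anti (3,4-trans), while the buffered acid-free medium leaves the 4-acetate of 13 un-ionized.

Step 17
Reactants: 23 protected trimer
Product: 24 deacetylated trimer (free 3-OH on the top unit; free 3-OH on the middle unit; free 4-OH on the lower unit; nine benzyl ethers plus the 4-methoxybenzyl ether plus the bromine retained)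
Conditions: K2CO3, MeOH/THF, rt
Reagents that add atoms: none
Why: Base-catalysed transesterification (methanolysis) removes both acetates without touching the ethers or the interflavan bonds.

Step 18
Reactants: 24 deacetylated trimer
Product: 25 CNP0140823.3 (target)
Conditions: H2 (1 atm), Pd(OH)2/C, Et3N (1.2 equiv), THF/MeOH (degassed), rt; filtration under argon
Reagents that add atoms: none
Why: Catalytic hydrogenolysis cleaves the nine benzyl ethers and the 4-methoxybenzyl ether and reduces the C6–Br bond of the top unit, the amine trapping HBr and keeping the medium non-acidic so that the benzylic 4-OH of the lower unit is spared.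

**Compound list**

1 | 4-methoxybenzyl alcohol | COc1ccc(CO)cc1 | starting material
2 | 2-chloro-N-methoxy-N-methylacetamide | CON(C)C(=O)CCl | starting material
3 | N-methoxy-2-[(4-methoxybenzyl)oxy]-N-methylacetamide | CON(C)C(=O)COCc1ccc(OC)cc1 | intermediate
4 | 3-fluorocatechol | Oc1cccc(F)c1O | starting material
5 | 1,2-bis(benzyloxy)-3-fluorobenzene | Fc1cccc(OCc2ccccc2)c1OCc1ccccc1 | intermediate
6 | [3,4-bis(benzyloxy)-2-fluorophenyl]lithium | [Li]c1ccc(OCc2ccccc2)c(OCc2ccccc2)c1F | intermediate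
7 | 1-[3,4-bis(benzyloxy)-2-fluorophenyl]-2-[(4-methoxybenzyl)oxy]ethan-1-one | COc1ccc(COCC(=O)c2ccc(OCc3ccccc3)c(OCc3ccccc3)c2F)cc1 | intermediate
8 | 4-(benzyloxy)benzoyl chloride | O=C(Cl)c1ccc(OCc2ccccc2)cc1 | starting material
9 | lithium enolate of 1-[3,4-bis(benzyloxy)-2-fluorophenyl]-3-[4-(benzyloxy)phenyl]-2-[(4-methoxybenzyl)oxy]propane-1,3-dione | [Li+].[O-]C(=C(OCc1ccc(OC)cc1)C(=O)c1ccc(OCc2ccccc2)c(OCc2ccccc2)c1F)c1ccc(OCc2ccccc2)cc1 | intermediate
10 | 7,8-bis(benzyloxy)-2-[4-(benzyloxy)phenyl]-3-[(4-methoxybenzyl)oxy]-4H-chromen-4-one | COc1ccc(COc2c(-c3ccc(OCc4ccccc4)cc3)oc3c(OCc4ccccc4)c(OCc4ccccc4)ccc3c2=O)cc1 | intermediate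
11 | (2R,3S)-7,8-bis(benzyloxy)-2-[4-(benzyloxy)phenyl]-3-[(4-methoxybenzyl)oxy]chroman-4-one (2,3-cis) | c1ccccc1COc2ccc(cc2)[C@H]3Oc4c(ccc(OCc5ccccc5)c4OCc6ccccc6)C(=O)[C@H]3OCc7ccc(OC)cc7 | intermediate
12 | (2R,3R,4R)-7,8-bis(benzyloxy)-2-[4-(benzyloxy)phenyl]-3-[(4-methoxybenzyl)oxy]chroman-4-ol (2,3-cis-3,4-cis) | c1ccccc1COc2ccc(cc2)[C@H]3Oc4c(ccc(OCc5ccccc5)c4OCc6ccccc6)[C@@H](O)[C@H]3OCc7ccc(OC)cc7 | intermediate
13 | (2R,3S,4R)-7,8-bis(benzyloxy)-2-[4-(benzyloxy)phenyl]-3-[(4-methoxybenzyl)oxy]chroman-4-yl acetate (all-cis) | c1ccccc1COc2ccc(cc2)[C@H]3Oc4c(ccc(OCc5ccccc5)c4OCc6ccccc6)[C@@H](OC(C)=O)[C@H]3OCc7ccc(OC)cc7 | intermediate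
14 | (2R,3R)-7,8-bis(benzyloxy)-2-[4-(benzyloxy)phenyl]-3-[(4-methoxybenzyl)oxy]chroman-4-one (2,3-trans) | c1ccccc1COc2ccc(cc2)[C@H]3Oc4c(ccc(OCc5ccccc5)c4OCc6ccccc6)C(=O)[C@@H]3OCc7ccc(OC)cc7 | intermediate
15 | (2R,3R)-7,8-bis(benzyloxy)-2-[4-(benzyloxy)phenyl]-3-hydroxychroman-4-one (2,3-trans) | c1ccccc1COc2ccc(cc2)[C@H]3Oc4c(ccc(OCc5ccccc5)c4OCc6ccccc6)C(=O)[C@@H]3O | intermediate
16 | (2R,3S,4R)-7,8-bis(benzyloxy)-2-[4-(benzyloxy)phenyl]chromane-3,4-diol (2,3-trans-3,4-trans) | c1ccccc1COc2ccc(cc2)[C@H]3Oc4c(ccc(OCc5ccccc5)c4OCc6ccccc6)[C@@H](O)[C@@H]3O | intermediate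
17 | (2R,3S,4R)-7,8-bis(benzyloxy)-2-[4-(benzyloxy)phenyl]-6-bromochromane-3,4-diol | c1ccccc1COc2ccc(cc2)[C@H]3Oc4c(cc(Br)c(OCc5ccccc5)c4OCc6ccccc6)[C@@H](O)[C@@H]3O | intermediate
18 | (2R,3R,4R)-7,8-bis(benzyloxy)-2-[4-(benzyloxy)phenyl]-6-bromochromane-3,4-diyl diacetate (2,3-trans-3,4-trans) | c1ccccc1COc2ccc(cc2)[C@H]3Oc4c(cc(Br)c(OCc5ccccc5)c4OCc6ccccc6)[C@@H](OC(C)=O)[C@@H]3OC(C)=O | intermediate
19 | (2R,3R,4R)-4-(benzylsulfanyl)-7,8-bis(benzyloxy)-2-[4-(benzyloxy)phenyl]-6-bromochroman-3-yl acetate (2,3-trans-3,4-trans) | c1ccccc1COc2ccc(cc2)[C@H]3Oc4c(cc(Br)c(OCc5ccccc5)c4OCc6ccccc6)[C@@H](SCc7ccccc7)[C@@H]3OC(C)=O | intermediate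
20 | [(2R,3R,4R)-3-acetoxy-4-(benzylsulfanyl)-7,8-bis(benzyloxy)-2-[4-(benzyloxy)phenyl]chroman-6-yl]boronic acid | c1ccccc1COc2ccc(cc2)[C@H]3Oc4c(cc(B(O)O)c(OCc5ccccc5)c4OCc6ccccc6)[C@@H](SCc7ccccc7)[C@@H]3OC(C)=O | intermediate
21 | mixed boronic ester: O3 of diol 17 bound to the boron of 20 (aryl(hydroxy)boryl ester; 4-OH of the diol unit free) | c1ccccc1COc2ccc(cc2)[C@H]3Oc4c(cc(Br)c(OCc5ccccc5)c4OCc6ccccc6)[C@@H](O)[C@@H]3OB(O)c1cc2c(c(OCc4ccccc4)c1OCc1ccccc1)O[C@H](c1ccc(OCc4ccccc4)cc1)[C@@H](OC(C)=O)[C@@H]2SCc1ccccc1 | intermediate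
22 | protected dimer: top unit (6-bromo; 7,8,4′-tri-O-benzyl; (2R)-2,3-trans-3,4-cis; free 3-OH) bound through C4 to C6 of the middle unit (3-O-acetyl; 4-benzylsulfanyl; 7,8,4′-tri-O-benzyl; (2R)-2,3-trans-3,4-trans) | c1ccccc1CS[C@@H]2c3cc([C@H]4c5cc(Br)c(OCc6ccccc6)c(OCc6ccccc6)c5O[C@H](c5ccc(OCc6ccccc6)cc5)[C@H]4O)c(OCc4ccccc4)c(OCc4ccccc4)c3O[C@H](c3ccc(OCc4ccccc4)cc3)[C@H]2OC(C)=O | intermediate
23 | protected trimer: top unit (6-bromo, free 3-OH) bound C4 to C6 of the middle unit (3-O-acetyl), which is bound C4 to C6 of the lower unit (all-cis; 3-O-(4-methoxybenzyl); 4-O-acetyl); nine phenolic benzyl ethers | c1ccccc1COc1ccc([C@H]2Oc3c(cc([C@@H]4c5cc([C@H]6c7cc(Br)c(OCc8ccccc8)c(OCc8ccccc8)c7O[C@H](c7ccc(OCc8ccccc8)cc7)[C@H]6O)c(OCc6ccccc6)c(OCc6ccccc6)c5O[C@H](c5ccc(OCc6ccccc6)cc5)[C@H]4OC(C)=O)c(OCc4ccccc4)c3OCc3ccccc3)[C@@H](OC(C)=O)[C@H]2OCc2ccc(OC)cc2)cc1 | intermediate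
24 | deacetylated trimer: as 23 with free 3-OH on the middle unit and free 4-OH on the lower unit | c1ccccc1COc1ccc([C@H]2Oc3c(cc([C@@H]4c5cc([C@H]6c7cc(Br)c(OCc8ccccc8)c(OCc8ccccc8)c7O[C@H](c7ccc(OCc8ccccc8)cc7)[C@H]6O)c(OCc6ccccc6)c(OCc6ccccc6)c5O[C@H](c5ccc(OCc6ccccc6)cc5)[C@H]4O)c(OCc4ccccc4)c3OCc3ccccc3)[C@@H](O)[C@H]2OCc2ccc(OC)cc2)cc1 | intermediate
25 | CNP0140823.3 | Oc1ccc([C@H]2Oc3c(cc([C@@H]4c5cc([C@H]6c7ccc(O)c(O)c7O[C@H](c7ccc(O)cc7)[C@H]6O)c(O)c(O)c5O[C@H](c5ccc(O)cc5)[C@H]4O)c(O)c3O)[C@@H](O)[C@H]2O)cc1 | target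

**Totals**

Total step count: 18.
Longest linear sequence: 15 steps (4 → 5 → 7 → 10 → 11 → 14 → 15 → 16 → 17 → 18 → 19 → 20 → 22 → 23 → 24 → 25, that is steps 2 to 5 and 8 to 18); steps 1, 6 and 7 are side branches.

**Steps most likely to fail**

1. Step 15 (Proposed new method). The boronic acid may lose boron by protodeboronation in the fluoroalcohol, the C4–O bond may not ionize under such mild activation, or the arene may be captured outside the borate tether, which would remove the facial control.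

2. Step 5. The tetrasubstituted 3-alkoxy enone may be hydrogenated slowly or with poor facial selectivity, the carbonyl may be reduced further before the enone is consumed, and the cis-ketone may epimerize at C3 on the basic catalyst. The fallback sets out from 10. Heterogeneous syn-hydrogenation (H2, 50 bar, Raney Ni, EtOAc/EtOH) should give the racemic all-cis alcohol F1. Acylation with (1S)-camphanic chloride (pyridine, DMAP) gives two diastereomeric esters, and the (2R,3S,4R)-camphanate F2 is separated from the (2S,3R,4S)-camphanate F3 by chromatography or crystallization. Methanolysis of F2 (K2CO3, MeOH) gives 12, which enters step 7 directly. Dess–Martin oxidation of the remainder of this 12 (NaHCO3, CH2Cl2, 0 °C) returns to 11 for step 8.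

3. Step 18. Hydrogenolysis of the benzylic C4–O bond of the lower unit may compete with debenzylation, and the free polyphenol may oxidize during isolation. The fallback sets out from 24. MnO2 in CH2Cl2 oxidizes only the benzylic 4-OH of the lower unit to give the trimer ketone F4. Hydrogenolysis (H2, Pd(OH)2/C, Et3N) then gives the free phenolic 3-hydroxyflavanone trimer F5, whose lower unit is 2,3-cis. NaBH4 in MeOH at 0 °C reduces the C4 carbonyl anti to the axial 3-OH, the classical route from dihydroflavonols to flavan-3,4-diols, and returns to 25.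

**Further compounds**

F1 | step 5 | racemic all-cis 7,8-bis(benzyloxy)-2-[4-(benzyloxy)phenyl]-3-[(4-methoxybenzyl)oxy]chroman-4-ol (12 and its enantiomer) | c1ccccc1COc2ccc(cc2)[C@H]3Oc4c(ccc(OCc5ccccc5)c4OCc6ccccc6)[C@@H](O)[C@H]3OCc7ccc(OC)cc7.c1ccccc1COc2ccc(cc2)[C@@H]3Oc4c(ccc(OCc5ccccc5)c4OCc6ccccc6)[C@H](O)[C@@H]3OCc7ccc(OC)cc7
F2 | step 5 | (1S)-camphanate of (2R,3R,4R)-12 at O4 | c1ccccc1COc2ccc(cc2)[C@H]3Oc4c(ccc(OCc5ccccc5)c4OCc6ccccc6)[C@@H](OC(=O)[C@@]89CC[C@@](C)(C(=O)O8)C9(C)C)[C@H]3OCc7ccc(OC)cc7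
F3 | step 5 | (1S)-camphanate of the (2S,3S,4S)-enantiomer of 12 at O4 | c1ccccc1COc2ccc(cc2)[C@@H]3Oc4c(ccc(OCc5ccccc5)c4OCc6ccccc6)[C@H](OC(=O)[C@@]89CC[C@@](C)(C(=O)O8)C9(C)C)[C@@H]3OCc7ccc(OC)cc7
F4 | step 18 | trimer ketone: 24 with C4 of the lower unit oxidized to the carbonyl (lower unit 2,3-cis) | c1ccccc1COc1ccc([C@H]2Oc3c(cc([C@@H]4c5cc([C@H]6c7cc(Br)c(OCc8ccccc8)c(OCc8ccccc8)c7O[C@H](c7ccc(OCc8ccccc8)cc7)[C@H]6O)c(OCc6ccccc6)c(OCc6ccccc6)c5O[C@H](c5ccc(OCc6ccccc6)cc5)[C@H]4O)c(OCc4ccccc4)c3OCc3ccccc3)C(=O)[C@H]2OCc2ccc(OC)cc2)cc1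
F5 | step 18 | free phenolic trimer with the lower unit as the 2,3-cis-3-hydroxyflavan-4-one | Oc1ccc([C@H]2Oc3c(cc([C@@H]4c5cc([C@H]6c7ccc(O)c(O)c7O[C@H](c7ccc(O)cc7)[C@H]6O)c(O)c(O)c5O[C@H](c5ccc(O)cc5)[C@H]4O)c(O)c3O)C(=O)[C@H]2O)cc1
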